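Ring B is built, not functionalised: its six carbons are assembled around the prenyl-bearing carbon C3', which lies between the oxygenated carbons C2' and C4', while C1' carries C3 of the chroman (rings A and C). Photolysis of an enantiopure chroman-3-yl alkenyl diazomethyl ketone gives a vinylketene that is captured by a prenyl-substituted siloxyalkyne. Wolff shift, [2+2] addition, cyclobutenone opening and 6π closure form four C–C bonds and ring B in one operation, leaving the C2' hydroxyl free and O4' silylated. The precursor is an (R)-7-(methoxymethoxy)chroman with an (E)-CH=CH–CO–CHN2 chain at C3, its stereocentre set by asymmetric hydrogenation. The dimethylpyran is then fused at O4'/C5'.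

Key step: step 9

Remarks on the chemistry
- Atom labels: chroman O1, C2, C3, C4, C4a–C8a (ring A aromatic, ring C heterocycle); ring B C1'–C6', with C1' bonded to C3.
- Ynolate formation by ester homologation adds one carbon beyond the acyl chain. The prenyl-bearing siloxyalkyne 18 therefore needs ethyl 4-methylpent-3-enoate (15); a 5-methylhex-4-enoate ester would place a homoprenyl group on C3'.
- Assumption: the ligand antipode that delivers the (S)-acid 8 in step 4 is assigned on a test scale; both antipodes are accessible.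
- The pyran is closed by condensation with 3-methylbut-2-enal after desilylation. C5' is the only free carbon ortho to a ring B hydroxyl, so O2' needs no protection.

Step 1
Reactants: 1 2,4-dihydroxybenzaldehyde
Product: 2 2-hydroxy-4-(methoxymethoxy)benzaldehyde
Conditions: MOMCl, K2CO3, acetone, 0 °C → rt
Reagents that add atoms: chloromethyl methyl ether, COCCl
Why: Williamson-type O-alkylation is selective for the 4-hydroxyl because the 2-hydroxyl is held in a hydrogen bond to the formyl group and is the weaker nucleophile under weak base.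

Step 2
Reactants: 2 2-hydroxy-4-(methoxymethoxy)benzaldehyde; 3 acrylonitrile
Product: 5 7-(methoxymethoxy)-2H-chromene-3-carbonitrile, via aldol adduct 4 (not isolated)
Conditions: DABCO (0.3 equiv), neat 3 (excess), 80 °C
Reagents that add atoms: none
Why: DABCO-mediated Baylis–Hillman/oxa-Michael cascade, in which phenoxide conjugate addition and aldol closure give 4 and dehydration gives the conjugated chromene nitrile, the standard annulation of salicylaldehydes with acrylonitrile.

Step 3
Reactants: 5 7-(methoxymethoxy)-2H-chromene-3-carbonitrile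
Product: 7 7-(methoxymethoxy)-2H-chromene-3-carboxylic acid, via primary amide 6 (not isolated)
Conditions: 10% aq. NaOH, reflux; then 1 M HCl, 0 °C, to pH 3–4
Reagents that add atoms: sodium hydroxide, [Na+].[OH-]; water, O
Why: Alkaline nitrile hydrolysis runs through amide 6 to the carboxylate; the aryl MOM acetal is inert to base and should survive a brief cold acidification.

Step 4
Reactants: 7 7-(methoxymethoxy)-2H-chromene-3-carboxylic acid
Product: 8 (S)-7-(methoxymethoxy)chroman-3-carboxylic acid
Conditions: [Ir(cod)(SIPHOX)]BArF (1 mol%; ligand of like axial and central configuration, as the enantiomer that delivers 8), H2 (6 atm), Et3N (0.5 equiv), MeOH, rt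
Reagents that add atoms: none
Why: Carboxylate-directed iridium asymmetric hydrogenation of a trisubstituted α,β-unsaturated acid, in which the chiral spiro phosphine–oxazoline ligand fixes the face of hydrogen delivery to C3 and so sets the only stereocentre as S.

Step 5
Reactants: 8 (S)-7-(methoxymethoxy)chroman-3-carboxylic acid
Product: 9 (R)-[7-(methoxymethoxy)chroman-3-yl]methanol
Conditions: BH3·SMe2, THF, 0 °C → rt; then H2O
Reagents that add atoms: none
Why: Borane reduces the carboxylic acid chemoselectively under non-basic conditions, so the α-centre is not enolised; the descriptor changes to R through CIP priorities only.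

Step 6
Reactants: 9 (R)-[7-(methoxymethoxy)chroman-3-yl]methanol; 10 1-(triphenyl-λ5-phosphanylidene)propan-2-one
Product: 12 (R,E)-4-[7-(methoxymethoxy)chroman-3-yl]but-3-en-2-one, via aldehyde 11 (not isolated)
Conditions: Dess–Martin periodinane, NaHCO3, CH2Cl2, 0 °C → rt; then 10 (2 equiv), rt → 40 °C
Reagents that add atoms: none
Why: Buffered Dess–Martin oxidation gives the epimerisable α-branched aldehyde 11, which is trapped in the same flask by the stabilised ylide (Wittig reaction) to give the E-enone without contact with base or silica.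

Step 7
Reactants: 12 (R,E)-4-[7-(methoxymethoxy)chroman-3-yl]but-3-en-2-one
Product: 14 (R,E)-1-diazo-4-[7-(methoxymethoxy)chroman-3-yl]but-3-en-2-one, via trifluoroacetyl diketone 13 (not isolated)
Conditions: LiN(SiMe3)2, THF, −78 °C; CF3CO2CH2CF3; cold 1 M HCl quench; then 4-acetamidobenzenesulfonyl azide, Et3N, H2O, MeCN, rt
Reagents that add atoms: 4-acetamidobenzenesulfonyl azide, CC(=O)Nc1ccc(cc1)S(=O)(=O)N=[N+]=[N-]; 2,2,2-trifluoroethyl trifluoroacetate, O=C(OCC(F)(F)F)C(F)(F)F (atoms kept only in 13)
Why: Detrifluoroacetylative Regitz diazo transfer, in which kinetic deprotonation at the methyl group and Claisen trifluoroacetylation give 13, whose activated methylene takes the diazo group with loss of the trifluoroacetyl unit; the γ C3–H is not touched.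

Step 8
Reactants: 15 ethyl 4-methylpent-3-enoate
Product: 18 triisopropyl[(5-methylhex-4-en-1-yn-1-yl)oxy]silane, via dibromo enolate 16 (not isolated), via lithium ynolate 17 (not isolated)
Conditions: CH2Br2, LiTMP (lithium 2,2,6,6-tetramethylpiperidide), THF, −78 °C; 15; n-BuLi, −78 → 0 °C; i-Pr3SiCl, −78 °C → rt
Reagents that add atoms: dibromomethane, BrCBr; chlorotri(propan-2-yl)silane, CC(C)[Si](Cl)(C(C)C)C(C)C; lithium 2,2,6,6-tetramethylpiperidide, [Li]N1C(C)(C)CCCC1(C)C (lithium kept only in 16 and 17)
Why: Kowalski ester homologation stopped at the ynolate, in which dibromomethyllithium adds to the ester, bromine–lithium exchange on 16 triggers 1,2-shift of the prenyl group to give 17, and the bulky silyl chloride reacts at oxygen.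

Step 9
Reactants: 14 (R,E)-1-diazo-4-[7-(methoxymethoxy)chroman-3-yl]but-3-en-2-one; 18 triisopropyl[(5-methylhex-4-en-1-yn-1-yl)oxy]silane
Product: 23 (R)-6-[7-(methoxymethoxy)chroman-3-yl]-2-(3-methylbut-2-en-1-yl)-3-[(triisopropylsilyl)oxy]phenol, via vinylketene 19 (not isolated), via vinylcyclobutenone 20 (not isolated), via dienylketene 21 (not isolated), via cyclohexadienone 22 (not isolated)
Conditions: hν (450 W medium-pressure Hg lamp, Pyrex), 18 (1.5 equiv), degassed ClCH2CH2Cl, rt; then 80 °C in the dark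
Reagents that add atoms: none
Why: Light expels N2 from 14 and the alkenyl group migrates to the former diazo carbon (Wolff rearrangement, bond C5'–C6') to give vinylketene 19; the polarised siloxyalkyne then adds across its C=C in a polar [2+2] cycloaddition (bonds C2'–C3' and C4'–C5') to give cyclobutenone 20. Thermal 4π-electrocyclic opening of 20 gives dienylketene 21, whose ketene carbon C2' and diene terminus C1' join in a 6π-electrocyclisation that closes ring B as dienone 22, and tautomerisation gives phenol 23. The closest known reaction type is the diazoketone (Wolff) variant of the Danheiser benzannulation with siloxyalkynes, which gives resorcinol monosilyl ethers. No stereocentre is formed in the product, and C3 of the chroman is never part of an enolisable or conjugated system under neutral photolysis, so it should be carried through unchanged. The only selectivity needed is the orientation of the [2+2] step, which the alkyne itself secures: its prenyl-bearing carbon is the nucleophilic terminus and bonds to the ketene carbonyl carbon, so prenyl lands on C3' between the free C2' hydroxyl and the silylated O4'. Excess 18 and the heating period are meant to drain residual 20 and to limit acylation of the hindered phenol by ketene.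

Step 10
Reactants: 23 (R)-6-[7-(methoxymethoxy)chroman-3-yl]-2-(3-methylbut-2-en-1-yl)-3-[(triisopropylsilyl)oxy]phenol
Product: 24 (R)-4-[7-(methoxymethoxy)chroman-3-yl]-2-(3-methylbut-2-en-1-yl)benzene-1,3-diol
Conditions: Bu4NF, AcOH, THF, 0 °C
Reagents that add atoms: none
Why: Fluoride cleaves the aryl silyl ether through Si–F bond formation while acetic acid buffers the electron-rich resorcinolate; the MOM acetal and the alkenes are inert.

Step 11
Reactants: 24 (R)-4-[7-(methoxymethoxy)chroman-3-yl]-2-(3-methylbut-2-en-1-yl)benzene-1,3-diol; 25 3-methylbut-2-enal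
Product: 27 (R)-6-[7-(methoxymethoxy)chroman-3-yl]-2,2-dimethyl-8-(3-methylbut-2-en-1-yl)-2H-chromen-7-ol, via quinone methide 26 (not isolated)
Conditions: ethylenediammonium diacetate (20 mol%), toluene, reflux
Reagents that add atoms: none
Why: Knoevenagel-type condensation at C5', dehydration to ortho-quinone methide 26 and oxa-6π electrocyclisation (formal [3+3] chromene annulation) can only give the linear pyran on O4'/C5', because C5' is the sole free carbon ortho to a hydroxyl and ring A has no free hydroxyl.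

Step 12
Reactants: 27 (R)-6-[7-(methoxymethoxy)chroman-3-yl]-2,2-dimethyl-8-(3-methylbut-2-en-1-yl)-2H-chromen-7-ol
Product: 28 (R)-6-(7-hydroxychroman-3-yl)-2,2-dimethyl-8-(3-methylbut-2-en-1-yl)-2H-chromen-7-ol
Conditions: 3 M aq. HCl/MeOH, rt → 40 °C, monitored; NaHCO3 quench
Reagents that add atoms: none
Why: Acid-catalysed acetal methanolysis frees the 7-hydroxyl, and under dilute acid near room temperature acetal cleavage is expected to outpace protonation of the prenyl and chromene double bonds.

Compound list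
1 | 2,4-dihydroxybenzaldehyde | O=Cc1ccc(O)cc1O | starting material
2 | 2-hydroxy-4-(methoxymethoxy)benzaldehyde | O=Cc1ccc(OCOC)cc1O | intermediate
3 | acrylonitrile | C=CC#N | starting material
4 | 4-hydroxy-7-(methoxymethoxy)chroman-3-carbonitrile (aldol adduct, racemic diastereomer mixture) | N#CC1COc2cc(OCOC)ccc2C1O | intermediate
5 | 7-(methoxymethoxy)-2H-chromene-3-carbonitrile | N#CC1=Cc2ccc(OCOC)cc2OC1 | intermediate
6 | 7-(methoxymethoxy)-2H-chromene-3-carboxamide | NC(=O)C1=Cc2ccc(OCOC)cc2OC1 | intermediate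
7 | 7-(methoxymethoxy)-2H-chromene-3-carboxylic acid | OC(=O)C1=Cc2ccc(OCOC)cc2OC1 | intermediate
8 | (S)-7-(methoxymethoxy)chroman-3-carboxylic acid | OC(=O)[C@@H]1COc2cc(OCOC)ccc2C1 | intermediate
9 | (R)-[7-(methoxymethoxy)chroman-3-yl]methanol | OC[C@@H]1COc2cc(OCOC)ccc2C1 | intermediate
10 | 1-(triphenyl-λ5-phosphanylidene)propan-2-one | CC(=O)C=P(c1ccccc1)(c1ccccc1)c1ccccc1 | starting material
11 | (S)-7-(methoxymethoxy)chroman-3-carbaldehyde | O=C[C@@H]1COc2cc(OCOC)ccc2C1 | intermediate
12 | (R,E)-4-[7-(methoxymethoxy)chroman-3-yl]but-3-en-2-one | CC(=O)/C=C/[C@@H]1COc2cc(OCOC)ccc2C1 | intermediate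
13 | (R,E)-1,1,1-trifluoro-6-[7-(methoxymethoxy)chroman-3-yl]hex-5-ene-2,4-dione | O=C(CC(=O)C(F)(F)F)/C=C/[C@@H]1COc2cc(OCOC)ccc2C1 | intermediate
14 | (R,E)-1-diazo-4-[7-(methoxymethoxy)chroman-3-yl]but-3-en-2-one | [N-]=[N+]=CC(=O)/C=C/[C@@H]1COc2cc(OCOC)ccc2C1 | intermediate
15 | ethyl 4-methylpent-3-enoate | CCOC(=O)CC=C(C)C | starting material
16 | lithium 1,1-dibromo-5-methylhexa-1,4-dien-2-olate | [Li+].[O-]C(CC=C(C)C)=C(Br)Br | intermediate
17 | lithium 5-methylhex-4-en-1-yn-1-olate | [Li+].[O-]C#CCC=C(C)C | intermediate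
18 | triisopropyl[(5-methylhex-4-en-1-yn-1-yl)oxy]silane | CC(C)=CCC#CO[Si](C(C)C)(C(C)C)C(C)C | intermediate
19 | (R,E)-4-[7-(methoxymethoxy)chroman-3-yl]buta-1,3-dien-1-one (vinylketene) | O=C=C/C=C/[C@@H]1COc2cc(OCOC)ccc2C1 | intermediate
20 | 4-{(E)-2-[(R)-7-(methoxymethoxy)chroman-3-yl]ethenyl}-2-(3-methylbut-2-en-1-yl)-3-[(triisopropylsilyl)oxy]cyclobut-2-en-1-one (ring C4 epimers) | O=C1C(CC=C(C)C)=C(O[Si](C(C)C)(C(C)C)C(C)C)C1/C=C/[C@@H]2COc3cc(OCOC)ccc3C2 | intermediate
21 | 6-[(R)-7-(methoxymethoxy)chroman-3-yl]-2-(3-methylbut-2-en-1-yl)-3-[(triisopropylsilyl)oxy]hexa-1,3,5-trien-1-one, ketene carbon cis to the (E)-alkenyl group across C3=C4 (dienylketene) | O=C=C(CC=C(C)C)/C(O[Si](C(C)C)(C(C)C)C(C)C)=C\C=C\[C@@H]1COc2cc(OCOC)ccc2C1 | intermediate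
22 | 6-[(R)-7-(methoxymethoxy)chroman-3-yl]-2-(3-methylbut-2-en-1-yl)-3-[(triisopropylsilyl)oxy]cyclohexa-2,4-dien-1-one (C6 epimers) | O=C1C(CC=C(C)C)=C(O[Si](C(C)C)(C(C)C)C(C)C)C=CC1[C@@H]2COc3cc(OCOC)ccc3C2 | intermediate
23 | (R)-6-[7-(methoxymethoxy)chroman-3-yl]-2-(3-methylbut-2-en-1-yl)-3-[(triisopropylsilyl)oxy]phenol | CC(C)=CCc1c(O)c([C@@H]2COc3cc(OCOC)ccc3C2)ccc1O[Si](C(C)C)(C(C)C)C(C)C | intermediate
24 | (R)-4-[7-(methoxymethoxy)chroman-3-yl]-2-(3-methylbut-2-en-1-yl)benzene-1,3-diol | CC(C)=CCc1c(O)c([C@@H]2COc3cc(OCOC)ccc3C2)ccc1O | intermediate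
25 | 3-methylbut-2-enal | CC(C)=CC=O | starting material
26 | 3-hydroxy-4-[(R)-7-(methoxymethoxy)chroman-3-yl]-2-(3-methylbut-2-en-1-yl)-6-(3-methylbut-2-en-1-ylidene)cyclohexa-2,4-dien-1-one (ortho-quinone methide) | CC(C)=CCC1=C(O)C([C@@H]2COc3cc(OCOC)ccc3C2)=CC(=CC=C(C)C)C1=O | intermediate
27 | (R)-6-[7-(methoxymethoxy)chroman-3-yl]-2,2-dimethyl-8-(3-methylbut-2-en-1-yl)-2H-chromen-7-ol | CC(C)=CCc1c(O)c([C@@H]2COc3cc(OCOC)ccc3C2)cc2c1OC(C)(C)C=C2 | intermediate
28 | (R)-6-(7-hydroxychroman-3-yl)-2,2-dimethyl-8-(3-methylbut-2-en-1-yl)-2H-chromen-7-ol | CC(C)=CCc1c(O)c([C@@H]2COc3cc(O)ccc3C2)cc2c1OC(C)(C)C=C2 | target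

Total step count: 12.
Longest linear sequence: 11 steps (steps 1–7 and 9–12); step 8 is the one-step side branch.

Steps most likely to fail

1. Step 9. Photochemical E/Z isomerisation and secondary photoreactions of the diazo enone, ketene oligomerisation outrunning capture by the alkyne, or acylation of the new phenol by ketene may erode the annulation. The fallback generates the vinylketene thermally in the dark. It sets out from alcohol 9: aldehyde 11 (Dess–Martin oxidation as in step 6, used at once) would be condensed with the ylide from (2-carboxyethyl)triphenylphosphonium bromide and NaN(SiMe3)2 (THF, −78 °C) to give (R,Z)-4-[7-(methoxymethoxy)chroman-3-yl]but-3-enoic acid F1. Oxalyl chloride with catalytic DMF should give (R,Z)-4-[7-(methoxymethoxy)chroman-3-yl]but-3-enoyl chloride F2. Slow addition of F2 to Et3N and siloxyalkyne 18 in toluene at 80 °C should dehydrochlorinate it to (R,Z)-4-[7-(methoxymethoxy)chroman-3-yl]buta-1,3-dien-1-one F3. Ketenes made this way from acid chlorides are known to add to siloxyalkynes, so F3 should give the (Z)-alkenyl cyclobutenone F4, which on heating opens to the (Z)-terminated dienylketene F5. Closure of F5, slower because the terminal substituent points inward, gives dienone 22, and tautomerisation brings the sequence back to the route at 23.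

2. Step 11. Condensation at C5' may be slow, and oxidative degradation of the electron-rich resorcinol or ring closure of the prenyl group onto a neighbouring hydroxyl at reflux may compete. The fallback builds the pyran by an aryl propargyl ether Claisen rearrangement. It sets out from 23: NaH and MOMCl in DMF at 0 °C should give the 2',7-bis(methoxymethyl) ether of the 4'-silyl ether F6, and Bu4NF the 4'-phenol F7. Alkylation with 3-chloro-3-methylbut-1-yne (K2CO3, KI, catalytic CuI, acetone, reflux) should give the 1,1-dimethylpropargyl ether F8. Heating in N,N-diethylaniline at 180 °C should effect [3,3] shift to C5' (C3' is blocked) to give allenyl dienone F9, enolisation to allenylphenol F10, 1,5-hydrogen shift to quinone methide F11 and oxa-6π closure to the bis(methoxymethyl) chromene F12. Methanolysis under the conditions of step 12 removes both acetals and returns to the route at 28.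

3. Step 12. Protonation of the prenyl or chromene double bond may compete with acetal cleavage, leading to ring closure of the prenyl group onto O2' or to addition of methanol. The fallback avoids protic acid. It sets out from 27: Et3SiOTf and 2,2'-bipyridyl in CH2Cl2 at 0 °C should exchange the aryl MOM group for a triethylsilyl group (and silylate O2') to give the 2',7-bis(triethylsilyl) ether F13. Buffered Bu4NF (AcOH, THF, 0 °C) then frees both phenols and returns to the route at 28.

Further compounds
F1 | step 9 | (R,Z)-4-[7-(methoxymethoxy)chroman-3-yl]but-3-enoic acid | OC(=O)C/C=C\[C@@H]1COc2cc(OCOC)ccc2C1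
F2 | step 9 | (R,Z)-4-[7-(methoxymethoxy)chroman-3-yl]but-3-enoyl chloride | ClC(=O)C/C=C\[C@@H]1COc2cc(OCOC)ccc2C1
F3 | step 9 | (R,Z)-4-[7-(methoxymethoxy)chroman-3-yl]buta-1,3-dien-1-one | O=C=C/C=C\[C@@H]1COc2cc(OCOC)ccc2C1
F4 | step 9 | 4-{(Z)-2-[(R)-7-(methoxymethoxy)chroman-3-yl]ethenyl}-2-(3-methylbut-2-en-1-yl)-3-[(triisopropylsilyl)oxy]cyclobut-2-en-1-one | O=C1C(CC=C(C)C)=C(O[Si](C(C)C)(C(C)C)C(C)C)C1/C=C\[C@@H]2COc3cc(OCOC)ccc3C2
F5 | step 9 | dienylketene as 21 but with (Z)-alkene next to the chroman | O=C=C(CC=C(C)C)/C(O[Si](C(C)C)(C(C)C)C(C)C)=C\C=C/[C@@H]1COc2cc(OCOC)ccc2C1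
F6 | step 11 | (R)-triisopropyl{3-(methoxymethoxy)-4-[7-(methoxymethoxy)chroman-3-yl]-2-(3-methylbut-2-en-1-yl)phenoxy}silane | CC(C)=CCc1c(OCOC)c([C@@H]2COc3cc(OCOC)ccc3C2)ccc1O[Si](C(C)C)(C(C)C)C(C)C
F7 | step 11 | (R)-3-(methoxymethoxy)-4-[7-(methoxymethoxy)chroman-3-yl]-2-(3-methylbut-2-en-1-yl)phenol | CC(C)=CCc1c(OCOC)c([C@@H]2COc3cc(OCOC)ccc3C2)ccc1O
F8 | step 11 | (R)-7-(methoxymethoxy)-3-[2-(methoxymethoxy)-3-(3-methylbut-2-en-1-yl)-4-(2-methylbut-3-yn-2-yloxy)phenyl]chroman | CC(C)=CCc1c(OCOC)c([C@@H]2COc3cc(OCOC)ccc3C2)ccc1OC(C)(C)C#C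
F9 | step 11 | 3-(methoxymethoxy)-4-[(R)-7-(methoxymethoxy)chroman-3-yl]-2-(3-methylbut-2-en-1-yl)-6-(3-methylbuta-1,2-dien-1-yl)cyclohexa-2,4-dien-1-one | CC(C)=CCC1=C(OCOC)C([C@@H]2COc3cc(OCOC)ccc3C2)=CC(C=C=C(C)C)C1=O
F10 | step 11 | (R)-3-(methoxymethoxy)-4-[7-(methoxymethoxy)chroman-3-yl]-2-(3-methylbut-2-en-1-yl)-6-(3-methylbuta-1,2-dien-1-yl)phenol | CC(C)=CCc1c(OCOC)c([C@@H]2COc3cc(OCOC)ccc3C2)cc(C=C=C(C)C)c1O
F11 | step 11 | 3-(methoxymethoxy)-4-[(R)-7-(methoxymethoxy)chroman-3-yl]-2-(3-methylbut-2-en-1-yl)-6-(3-methylbut-2-en-1-ylidene)cyclohexa-2,4-dien-1-one | CC(C)=CCC1=C(OCOC)C([C@@H]2COc3cc(OCOC)ccc3C2)=CC(=CC=C(C)C)C1=O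
F12 | step 11 | (R)-7-(methoxymethoxy)-6-[7-(methoxymethoxy)chroman-3-yl]-2,2-dimethyl-8-(3-methylbut-2-en-1-yl)-2H-chromene | CC(C)=CCc1c(OCOC)c([C@@H]2COc3cc(OCOC)ccc3C2)cc2c1OC(C)(C)C=C2
F13 | step 12 | (R)-{[2,2-dimethyl-8-(3-methylbut-2-en-1-yl)-6-(7-triethylsilyloxychroman-3-yl)-2H-chromen-7-yl]oxy}triethylsilane | CC(C)=CCc1c(O[Si](CC)(CC)CC)c([C@@H]2COc3cc(O[Si](CC)(CC)CC)ccc3C2)cc2c1OC(C)(C)C=C2
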